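**Strategy**

The route rests on cutting ring A at two neighbouring atoms: O1–C8a and C8–bridge carbon. Because C8a bears the ring C oxygen and C8, flanked by the C7 oxygen, bears the carbon that links to ring D, the pair is made by adding an oxygen nucleophile and a carbon electrophile across a C8–C8a aryne. In one operation a lithium amide turns a fluoroarene alcohol into this aryne, the C2 alkoxide closes ring C, and the C8 aryllithium adds to the ring D aldehyde. The precursor is the per-benzylated anti (1R,2S) 1-aryl-3-(2-fluoroaryl)propane-1,2-diol 2-benzyl ether, built from methyl (S)-glycidate and a chelation-controlled ketone reduction.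

Key step: step 12

Remark 1: flavan numbering (O1, C2, C3, C4, C4a, C5 to C8, C8a) is used for the ring atoms of the precursor and of all later compounds; compounds 4 and 9 are taken to be commercial.

Remark 2: every hydroxyl except the C2 carbinol travels as a benzyl ether, so that one hydrogenolysis ends the synthesis, no acetal has to be cleaved beside a silane, and the C6–H between two ether oxygens is a poorer lithiation site than it would be between two chelating acetal ethers.

Remark 3: an alkyllithium may deprotonate a 3,5-dialkoxyfluorobenzene between the two ether oxygens in competition with the site beside fluorine; that site is therefore addressed by electrophilic bromination and bromine–magnesium exchange.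

**Route**

Step 1
Reactants: 1 5-fluororesorcinol
Product: 2 1,3-bis(benzyloxy)-5-fluorobenzene
Conditions: BnBr, K2CO3, DMF, rt
Reagents that add atoms: benzyl bromide, BrCc1ccccc1
Why: Williamson ether synthesis, in which both phenoxides are O-alkylated under mild carbonate conditions to give ethers that survive every later base, organometallic and hydride step.

Step 2
Reactants: 2 1,3-bis(benzyloxy)-5-fluorobenzene
Product: 3 1,5-bis(benzyloxy)-2-bromo-3-fluorobenzene
Conditions: NBS (1.0 equiv), MeCN, 0 °C → rt
Reagents that add atoms: N-bromosuccinimide, O=C1CCC(=O)N1Br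
Why: Electrophilic aromatic bromination, which should occur beside fluorine because that site is para to one benzyloxy group, ortho to the other and less hindered than the position between the two ethers (the two sites beside fluorine are equivalent).

Step 3
Reactants: 3 1,5-bis(benzyloxy)-2-bromo-3-fluorobenzene, 4 methyl (2S)-oxirane-2-carboxylate
Product: 6 methyl (2S)-3-[2,4-bis(benzyloxy)-6-fluorophenyl]-2-hydroxypropanoate, via arylmagnesium chloride 5 (not isolated)
Conditions: i-PrMgCl·LiCl, THF, 0 °C; then CuI (10 mol %), 4, −40 → −20 °C; aq. NH4Cl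
Reagents that add atoms: none
Why: Bromine–magnesium exchange, helped by the ortho fluorine and ortho ether, gives a Grignard reagent that is stable at 0 °C, and its CuI-catalysed SN2 opening of the epoxide at the unsubstituted carbon (a known route to 3-aryl lactates) leaves the C–O stereocentre of 4 untouched, so C3 of the flavan is taken from the chiral pool as S.

Step 4
Reactants: 6 methyl (2S)-3-[2,4-bis(benzyloxy)-6-fluorophenyl]-2-hydroxypropanoate
Product: 7 methyl (2S)-2-(benzyloxy)-3-[2,4-bis(benzyloxy)-6-fluorophenyl]propanoate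
Conditions: BnBr, Ag2O, CH2Cl2, rt, dark
Reagents that add atoms: benzyl bromide, BrCc1ccccc1
Why: Ag2O-mediated O-benzylation (a Williamson-type etherification without a free alkoxide) alkylates the α-hydroxy ester while avoiding both epimerisation of the α-centre and a 5-exo SNAr attack of an alkoxide on the neighbouring C–F carbon.

Step 5
Reactants: 7 methyl (2S)-2-(benzyloxy)-3-[2,4-bis(benzyloxy)-6-fluorophenyl]propanoate
Product: 8 (2S)-2-(benzyloxy)-3-[2,4-bis(benzyloxy)-6-fluorophenyl]-N-methoxy-N-methylpropanamide
Conditions: MeNH(OMe)·HCl, i-PrMgCl, THF, −20 → 0 °C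
Reagents that add atoms: N,O-dimethylhydroxylamine hydrochloride, CNOC.Cl
Why: Weinreb amide formation by aminolysis of the ester with the chloromagnesium amide at low temperature, a standard transformation that should not disturb the α-stereocentre.

Step 6
Reactants: 8 (2S)-2-(benzyloxy)-3-[2,4-bis(benzyloxy)-6-fluorophenyl]-N-methoxy-N-methylpropanamide, 9 4-bromo-1,2-bis(benzyloxy)benzene
Product: 11 (2S)-2-(benzyloxy)-3-[2,4-bis(benzyloxy)-6-fluorophenyl]-1-[3,4-bis(benzyloxy)phenyl]propan-1-one, via arylmagnesium bromide 10 (not isolated)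
Conditions: 9, Mg, THF, 40 °C; then 8, THF, 0 °C; aq. NH4Cl
Reagents that add atoms: none
Why: Weinreb ketone synthesis, in which the aryl Grignard reagent adds once because the chelated tetrahedral adduct persists until the mild quench, so the ketone forms without over-addition and without exposing its α-stereocentre to base.

Step 7
Reactants: 11 (2S)-2-(benzyloxy)-3-[2,4-bis(benzyloxy)-6-fluorophenyl]-1-[3,4-bis(benzyloxy)phenyl]propan-1-one
Product: 12 (1R,2S)-2-(benzyloxy)-3-[2,4-bis(benzyloxy)-6-fluorophenyl]-1-[3,4-bis(benzyloxy)phenyl]propan-1-ol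
Conditions: Zn(BH4)2, Et2O, −78 → −20 °C; aq. NH4Cl
Reagents that add atoms: none
Why: Chelation-controlled (Cram-chelate) hydride reduction, in which zinc bridges the carbonyl and the α-benzyloxy oxygen and hydride enters from the face of the chelate that carries the α-hydrogen, setting the new carbinol centre as 1R, anti to the 2S ether.

Step 8
Reactants: 13 2-methylphloroglucinol, 14 isobutyryl chloride
Product: 15 2-methyl-1-(2,4,6-trihydroxy-3-methylphenyl)propan-1-one
Conditions: AlCl3, PhNO2/CH2Cl2, 0 °C → rt; aq. HCl
Reagents that add atoms: none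
Why: Friedel–Crafts C-acylation of the highly activated triphenol, whose two free ring positions are equivalent, is a standard entry to acylphloroglucinols, and the product is deactivated against a second acylation.

Step 9
Reactants: 15 2-methyl-1-(2,4,6-trihydroxy-3-methylphenyl)propan-1-one
Product: 16 1-[4,6-bis(benzyloxy)-2-hydroxy-3-methylphenyl]-2-methylpropan-1-one
Conditions: BnBr (2.05 equiv), K2CO3, acetone, reflux
Reagents that add atoms: benzyl bromide, BrCc1ccccc1
Why: Site-selective Williamson etherification, in which the hydroxyl para to the ketone is the most acidic and, of the two chelated ortho hydroxyls, the one flanked by the methyl group is the more hindered, so two equivalents of benzyl bromide should leave that hydroxyl free.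

Step 10
Reactants: 16 1-[4,6-bis(benzyloxy)-2-hydroxy-3-methylphenyl]-2-methylpropan-1-one
Product: 17 1-[4,6-bis(benzyloxy)-2-methoxy-3-methylphenyl]-2-methylpropan-1-one
Conditions: MeI, K2CO3, DMF, 50 °C
Reagents that add atoms: iodomethane, CI
Why: Williamson O-methylation of the remaining hydrogen-bonded phenol with excess iodomethane under warming, where carbonate is too weak a base to enolise the hindered ketone.

Step 11
Reactants: 17 1-[4,6-bis(benzyloxy)-2-methoxy-3-methylphenyl]-2-methylpropan-1-one
Product: 19 2,6-bis(benzyloxy)-4-methoxy-3-methyl-5-(2-methylpropanoyl)benzaldehyde, via chloro(methoxy)methyl arene 18 (not isolated)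
Conditions: Cl2CHOMe, AgOSO2CF3, CH2Cl2, −78 → 0 °C; aq. NaHCO3
Reagents that add atoms: dichloromethyl methyl ether, COC(Cl)Cl; water, O
Why: Rieche formylation (electrophilic aromatic substitution) at the only free ring position, which is activated by two ortho oxygens and one para oxygen while the twisted ketone withdraws little, and the AgOSO2CF3-promoted variant runs cold without a strong Lewis acid that could cleave the benzyl ether next to the ketone.

Step 12
Reactants: 12 (1R,2S)-2-(benzyloxy)-3-[2,4-bis(benzyloxy)-6-fluorophenyl]-1-[3,4-bis(benzyloxy)phenyl]propan-1-ol, 19 2,6-bis(benzyloxy)-4-methoxy-3-methyl-5-(2-methylpropanoyl)benzaldehyde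
Product: 22 1-[4,6-bis(benzyloxy)-5-{hydroxy[(2R,3S)-3,5,7-tris(benzyloxy)-2-[3,4-bis(benzyloxy)phenyl]chroman-8-yl]methyl}-2-methoxy-3-methylphenyl]-2-methylpropan-1-one (both carbinol epimers), via alkoxide-tethered aryne 20 (not isolated), via C8 aryllithium 21 (not isolated)
Conditions: LiTMP (lithium 2,2,6,6-tetramethylpiperidide, 2.05 equiv, from 2,2,6,6-tetramethylpiperidine and n-BuLi), THF, −78 → −20 °C; then 19, −78 → 0 °C; aq. NH4Cl
Reagents that add atoms: none
Why: LiTMP first makes the C2 lithium alkoxide and then removes the C8 proton, the most acidic ring hydrogen because it lies between fluorine and the C7 benzyloxy group, and on warming the ortho-lithiated fluoroarene loses LiF to give the C8–C8a aryne 20. The tethered alkoxide adds to C8a in a 6-exo-dig closure (the second aryne carbon stays outside the new ring), which forms O1–C8a, completes ring C and leaves the carbanion on C8, where the adjacent C7 oxygen stabilises it inductively and by coordination to lithium. Aryllithium 21 then adds to the aldehyde of 19, a far better electrophile than its hindered, twisted isopropyl ketone, to make the C8–bridge carbon bond. The closest known reaction type is the anionic aryne cyclisation of halophenyl alkanols to chromans and dihydrobenzofurans with electrophile capture of the resulting aryllithium, a one-pot 1,2-difunctionalisation of an aryne. C2 and C3 keep their configuration because the C2–O bond is never broken, and the new carbinol centre forms without control as two epimers, which does not matter since step 13 removes it. The step needs C8 over C6 deprotonation, secured by the fluorine (a C6 anion cannot eliminate and is not formed once the two equivalents of base are spent), and oxygen at C8a with carbon at C8, secured by the tether length and by the polarisation of a 3-alkoxyaryne.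

Step 13
Reactants: 22 1-[4,6-bis(benzyloxy)-5-{hydroxy[(2R,3S)-3,5,7-tris(benzyloxy)-2-[3,4-bis(benzyloxy)phenyl]chroman-8-yl]methyl}-2-methoxy-3-methylphenyl]-2-methylpropan-1-one (both carbinol epimers)
Product: 23 1-[4,6-bis(benzyloxy)-2-methoxy-3-methyl-5-{[(2R,3S)-3,5,7-tris(benzyloxy)-2-[3,4-bis(benzyloxy)phenyl]chroman-8-yl]methyl}phenyl]-2-methylpropan-1-one
Conditions: Et3SiH, CF3CO2H, CH2Cl2, −20 → 0 °C
Reagents that add atoms: none
Why: Ionic hydrogenation (Kursanov–Parnes reduction), in which either epimer ionises to a diarylmethyl cation stabilised by the oxygenated rings A and D and triethylsilane delivers hydride to it faster than to the hindered, twisted ketone, which erases the carbinol stereocentre.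

Step 14
Reactants: 23 1-[4,6-bis(benzyloxy)-2-methoxy-3-methyl-5-{[(2R,3S)-3,5,7-tris(benzyloxy)-2-[3,4-bis(benzyloxy)phenyl]chroman-8-yl]methyl}phenyl]-2-methylpropan-1-one
Product: 24 pilosanol B
Conditions: H2 (1 atm), Pd(OH)2/C, THF/MeOH, rt
Reagents that add atoms: none
Why: Catalytic hydrogenolysis cleaves all seven benzyl ethers under neutral conditions that should leave the diarylmethane bridge, the hydrogen-bonded aryl ketone and the benzylic C2–O1 bond intact, as in standard deprotections of benzylated catechins.

**Compound list**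

1 | 5-fluororesorcinol (5-fluorobenzene-1,3-diol) | Oc1cc(O)cc(F)c1 | starting material
2 | 1,3-bis(benzyloxy)-5-fluorobenzene | Fc1cc(OCc2ccccc2)cc(OCc2ccccc2)c1 | intermediate
3 | 1,5-bis(benzyloxy)-2-bromo-3-fluorobenzene | Brc1c(F)cc(OCc2ccccc2)cc1OCc1ccccc1 | intermediate
4 | methyl (2S)-oxirane-2-carboxylate (methyl (S)-glycidate) | COC(=O)[C@@H]1CO1 | starting material
5 | [2,4-bis(benzyloxy)-6-fluorophenyl]magnesium chloride (formed in the flask, not isolated) | Cl[Mg]c1c(F)cc(OCc2ccccc2)cc1OCc1ccccc1 | intermediate
6 | methyl (2S)-3-[2,4-bis(benzyloxy)-6-fluorophenyl]-2-hydroxypropanoate | COC(=O)[C@@H](O)Cc1c(F)cc(OCc2ccccc2)cc1OCc1ccccc1 | intermediate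
7 | methyl (2S)-2-(benzyloxy)-3-[2,4-bis(benzyloxy)-6-fluorophenyl]propanoate | COC(=O)[C@@H](OCc1ccccc1)Cc1c(F)cc(OCc2ccccc2)cc1OCc1ccccc1 | intermediate
8 | (2S)-2-(benzyloxy)-3-[2,4-bis(benzyloxy)-6-fluorophenyl]-N-methoxy-N-methylpropanamide | CON(C)C(=O)[C@@H](OCc1ccccc1)Cc1c(F)cc(OCc2ccccc2)cc1OCc1ccccc1 | intermediate
9 | 4-bromo-1,2-bis(benzyloxy)benzene | Brc1ccc(OCc2ccccc2)c(OCc2ccccc2)c1 | starting material
10 | [3,4-bis(benzyloxy)phenyl]magnesium bromide (formed in the flask, not isolated) | Br[Mg]c1ccc(OCc2ccccc2)c(OCc2ccccc2)c1 | intermediate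
11 | (2S)-2-(benzyloxy)-3-[2,4-bis(benzyloxy)-6-fluorophenyl]-1-[3,4-bis(benzyloxy)phenyl]propan-1-one | O=C(c1ccc(OCc2ccccc2)c(OCc2ccccc2)c1)[C@@H](OCc1ccccc1)Cc1c(F)cc(OCc2ccccc2)cc1OCc1ccccc1 | intermediate
12 | (1R,2S)-2-(benzyloxy)-3-[2,4-bis(benzyloxy)-6-fluorophenyl]-1-[3,4-bis(benzyloxy)phenyl]propan-1-ol (anti; key-step precursor) | O[C@H](c1ccc(OCc2ccccc2)c(OCc2ccccc2)c1)[C@@H](OCc1ccccc1)Cc1c(F)cc(OCc2ccccc2)cc1OCc1ccccc1 | intermediate
13 | 2-methylphloroglucinol (2-methylbenzene-1,3,5-triol) | Cc1c(O)cc(O)cc1O | starting material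
14 | isobutyryl chloride (2-methylpropanoyl chloride) | CC(C)C(=O)Cl | starting material
15 | 2-methyl-1-(2,4,6-trihydroxy-3-methylphenyl)propan-1-one | CC(C)C(=O)c1c(O)c(C)c(O)cc1O | intermediate
16 | 1-[4,6-bis(benzyloxy)-2-hydroxy-3-methylphenyl]-2-methylpropan-1-one | CC(C)C(=O)c1c(O)c(C)c(OCc2ccccc2)cc1OCc1ccccc1 | intermediate
17 | 1-[4,6-bis(benzyloxy)-2-methoxy-3-methylphenyl]-2-methylpropan-1-one | COc1c(C)c(OCc2ccccc2)cc(OCc2ccccc2)c1C(=O)C(C)C | intermediate
18 | 1-{4,6-bis(benzyloxy)-5-[chloro(methoxy)methyl]-2-methoxy-3-methylphenyl}-2-methylpropan-1-one (racemic, formed in the flask, not isolated) | COC(Cl)c1c(OCc2ccccc2)c(C)c(OC)c(C(=O)C(C)C)c1OCc1ccccc1 | intermediate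
19 | 2,6-bis(benzyloxy)-4-methoxy-3-methyl-5-(2-methylpropanoyl)benzaldehyde (ring D aldehyde) | COc1c(C)c(OCc2ccccc2)c(C=O)c(OCc2ccccc2)c1C(=O)C(C)C | intermediate
20 | lithium (1R,2S)-2-(benzyloxy)-1-[3,4-bis(benzyloxy)phenyl]-3-[2,4-bis(benzyloxy)-5,6-didehydrophenyl]propan-1-olate (C8–C8a aryne, formed in the flask, not isolated) | [Li]O[C@H](c1ccc(OCc2ccccc2)c(OCc2ccccc2)c1)[C@@H](OCc1ccccc1)CC1=C(OCc2ccccc2)C=C(OCc2ccccc2)C#C1 | intermediate
21 | [(2R,3S)-3,5,7-tris(benzyloxy)-2-[3,4-bis(benzyloxy)phenyl]chroman-8-yl]lithium (formed in the flask, not isolated) | [Li]c1c(OCc2ccccc2)cc(OCc2ccccc2)c2c1O[C@H](c1ccc(OCc3ccccc3)c(OCc3ccccc3)c1)[C@@H](OCc1ccccc1)C2 | intermediate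
22 | 1-[4,6-bis(benzyloxy)-5-{hydroxy[(2R,3S)-3,5,7-tris(benzyloxy)-2-[3,4-bis(benzyloxy)phenyl]chroman-8-yl]methyl}-2-methoxy-3-methylphenyl]-2-methylpropan-1-one (both carbinol epimers; key-step product) | COc1c(C)c(OCc2ccccc2)c(C(O)c2c(OCc3ccccc3)cc(OCc3ccccc3)c3c2O[C@H](c2ccc(OCc4ccccc4)c(OCc4ccccc4)c2)[C@@H](OCc2ccccc2)C3)c(OCc2ccccc2)c1C(=O)C(C)C | intermediate
23 | 1-[4,6-bis(benzyloxy)-2-methoxy-3-methyl-5-{[(2R,3S)-3,5,7-tris(benzyloxy)-2-[3,4-bis(benzyloxy)phenyl]chroman-8-yl]methyl}phenyl]-2-methylpropan-1-one | COc1c(C)c(OCc2ccccc2)c(Cc2c(OCc3ccccc3)cc(OCc3ccccc3)c3c2O[C@H](c2ccc(OCc4ccccc4)c(OCc4ccccc4)c2)[C@@H](OCc2ccccc2)C3)c(OCc2ccccc2)c1C(=O)C(C)C | intermediate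
24 | pilosanol B, 1-[4,6-dihydroxy-2-methoxy-3-methyl-5-{[(2R,3S)-2-(3,4-dihydroxyphenyl)-3,5,7-trihydroxychroman-8-yl]methyl}phenyl]-2-methylpropan-1-one | COc1c(C)c(O)c(Cc2c(O)cc(O)c3c2O[C@H](c2ccc(O)c(O)c2)[C@@H](O)C3)c(O)c1C(=O)C(C)C | target

**Step count and risks**

Total step count: 14. Longest linear sequence: 10 steps (steps 1 to 7, then 12 to 14).

Steps most likely to fail:

1. Step 12. What may go wrong: lithiation at C6 in competition with C8, addition of the amide to the aryne in competition with ring closure, or slow addition of the doubly ortho-substituted aryllithium to the doubly ortho-substituted aldehyde while residual base deprotonates a benzylic ether position of 19. The fallback sets out from 12 and comes back at 22, and it separates ring closure from C8 substitution using known reactions. Treating 12 with KH in DMF with warming should close ring C by intramolecular nucleophilic aromatic substitution of fluoride by the C2 alkoxide (the benzylated C3 oxygen cannot compete), giving (2R,3S)-3,5,7-tris(benzyloxy)-2-[3,4-bis(benzyloxy)phenyl]chromane F1. NBS in CH2Cl2 at low temperature should then brominate C8, the site preferred in 5,7-dialkoxyflavans, giving (2R,3S)-3,5,7-tris(benzyloxy)-2-[3,4-bis(benzyloxy)phenyl]-8-bromochromane F2. Bromine–lithium exchange with n-BuLi in THF at −78 °C generates aryllithium 21, which is quenched with 19 to return to 22.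

2. Step 9. What may go wrong: poor discrimination between the two ketone-flanking hydroxyls, giving the regioisomeric bis(benzyl) ether, and some C-benzylation of the free ring position. The fallback sets out from 13 and comes back at 19, replacing steps 8 to 11, and it places the methyl ether by acidity instead of sterics. Vilsmeier–Haack formylation of 13 (POCl3, DMF, then water) should give 2,4,6-trihydroxy-3-methylbenzaldehyde F3. Its hydroxyl para to the aldehyde, the only one not hydrogen-bonded and the one next to the methyl group, is methylated selectively (MeI, one equivalent, K2CO3, acetone) to give 2,6-dihydroxy-4-methoxy-3-methylbenzaldehyde F4. Friedel–Crafts acylation of the last free ring position with 14 (TiCl4, CH2Cl2, 0 °C) gives 2,6-dihydroxy-4-methoxy-3-methyl-5-(2-methylpropanoyl)benzaldehyde F5, and benzylation of both chelated hydroxyls (BnBr, K2CO3, DMF, 60 °C) gives 19.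

3. Step 11. What may go wrong: sluggish substitution at a position flanked by two benzyloxy groups on a ring that carries an acyl group, and acid-promoted loss of the benzyl ether next to the ketone. The fallback sets out from 17 and comes back at 19, replacing electrophilic formylation by halogenation, cross-coupling and oxidative cleavage. NBS in MeCN should brominate the only free position to give 1-[4,6-bis(benzyloxy)-5-bromo-2-methoxy-3-methylphenyl]-2-methylpropan-1-one F6. Suzuki–Miyaura coupling with potassium vinyltrifluoroborate (Pd(OAc)2, 2-dicyclohexylphosphino-2′,6′-dimethoxybiphenyl, K2CO3, THF/H2O, 70 °C) gives 1-[4,6-bis(benzyloxy)-5-ethenyl-2-methoxy-3-methylphenyl]-2-methylpropan-1-one F7. Lemieux–Johnson cleavage (OsO4 cat., NaIO4, 2,6-lutidine, dioxane/H2O) then gives 19.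

**Further compounds**

F1 | step 12 | (2R,3S)-3,5,7-tris(benzyloxy)-2-[3,4-bis(benzyloxy)phenyl]chromane | c1c(OCc2ccccc2)cc(OCc2ccccc2)c2c1O[C@H](c1ccc(OCc3ccccc3)c(OCc3ccccc3)c1)[C@@H](OCc1ccccc1)C2
F2 | step 12 | (2R,3S)-3,5,7-tris(benzyloxy)-2-[3,4-bis(benzyloxy)phenyl]-8-bromochromane | Brc1c(OCc2ccccc2)cc(OCc2ccccc2)c2c1O[C@H](c1ccc(OCc3ccccc3)c(OCc3ccccc3)c1)[C@@H](OCc1ccccc1)C2
F3 | step 9 | 2,4,6-trihydroxy-3-methylbenzaldehyde | Cc1c(O)cc(O)c(C=O)c1O
F4 | step 9 | 2,6-dihydroxy-4-methoxy-3-methylbenzaldehyde | COc1cc(O)c(C=O)c(O)c1C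
F5 | step 9 | 2,6-dihydroxy-4-methoxy-3-methyl-5-(2-methylpropanoyl)benzaldehyde | COc1c(C)c(O)c(C=O)c(O)c1C(=O)C(C)C
F6 | step 11 | 1-[4,6-bis(benzyloxy)-5-bromo-2-methoxy-3-methylphenyl]-2-methylpropan-1-one | COc1c(C)c(OCc2ccccc2)c(Br)c(OCc2ccccc2)c1C(=O)C(C)C
F7 | step 11 | 1-[4,6-bis(benzyloxy)-5-ethenyl-2-methoxy-3-methylphenyl]-2-methylpropan-1-one | COc1c(C)c(OCc2ccccc2)c(C=C)c(OCc2ccccc2)c1C(=O)C(C)C
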